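The chain between the furan ring and the tetronic acid ring holds two (E)-trisubstituted alkenes, each a CH2–C(CH3)=CH–CH2–CH2 unit. Each unit is read as a 2,3-dihydrofuran cut open at its O1–C5 bond: C5 takes the incoming chain and the methyl group, C4 becomes the vinylic CH, and C3 and C2 become the two methylenes. In the key step a homoallylic alkyl group moves from copper to C5 of 5-lithio-2,3-dihydrofuran and iodomethane caps the alkenylcopper. This gives the furan-side alkene and two C–C bonds in one flask with defined E geometry. The precursor is the (S,E)-homoallylic iodide that already holds the silyl-protected C18 stereocentre and the first alkene.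

Key step: step 7

Remark: the target SMILES is read as (18S)-variabilin with a (Z) exocyclic alkene; the C18 stereocentre is bought in with 1 and never touched, and its label changes from R to S only because the CIP priorities change when bromine is replaced by carbon.

Remark: the THF solution of 8 from step 4 is made fresh, on the scale required, directly before each of steps 5 and 7; the preparation is written once.

Step 1
Reactants: 1 (R)-3-bromo-2-methylpropan-1-ol
Product: 2 (R)-(3-bromo-2-methylpropoxy)(tert-butyl)dimethylsilane
Conditions: TBSCl, imidazole, CH2Cl2, 0 °C → rt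
Reagents that add atoms: tert-butyldimethylsilyl chloride, CC(C)(C)[Si](C)(C)Cl
Why: Imidazole-promoted silylation of a primary alcohol is reliable and does not involve any bond at the stereocentre, which therefore stays as bought.

Step 2
Reactants: 2 (R)-(3-bromo-2-methylpropoxy)(tert-butyl)dimethylsilane; 3 oxirane
Product: 5 (S)-5-((tert-butyldimethylsilyl)oxy)-4-methylpentan-1-ol, via Grignard reagent 4 (not isolated)
Conditions: Mg, THF, reflux; then CuI (10 mol %), 3, THF, −30 → 0 °C; aq. NH4Cl
Reagents that add atoms: none
Why: Grignard formation followed by CuI-catalysed SN2 opening of the epoxide should add the two carbons as a primary alcohol, and the stereocentre, β to magnesium, takes no part.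

Step 3
Reactants: 5 (S)-5-((tert-butyldimethylsilyl)oxy)-4-methylpentan-1-ol
Product: 6 (S)-tert-butyl((5-iodo-2-methylpentyl)oxy)dimethylsilane
Conditions: I2, PPh3, imidazole, CH2Cl2, 0 °C → rt
Reagents that add atoms: iodine, II
Why: Appel-type iodination converts the primary alcohol by SN2 displacement of its alkoxyphosphonium ion, and the imidazole buffer should keep the silyl ether intact.

Step 4
Reactants: 7 2,3-dihydrofuran
Product: 8 5-lithio-2,3-dihydrofuran (THF solution used at once)
Conditions: t-BuLi (1 equiv), THF, −78 → 0 °C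
Reagents that add atoms: tert-butyllithium, [Li]C(C)(C)C
Why: The ring oxygen acidifies and directs metalation of the adjacent vinylic C5–H, so deprotonation with t-BuLi in THF should give the α-alkoxyalkenyllithium cleanly, a standard α-lithiation of a cyclic enol ether.

Step 5
Reactants: 6 (S)-tert-butyl((5-iodo-2-methylpentyl)oxy)dimethylsilane; 8 5-lithio-2,3-dihydrofuran; 9 iodomethane
Product: 14 (S,E)-9-((tert-butyldimethylsilyl)oxy)-4,8-dimethylnon-3-en-1-ol, via alkyllithium 10 (not isolated), via alkylcopper 11 (not isolated), via mixed lithium cuprate 12 (not isolated), via alkenylcopper alkoxide 13 (not isolated)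
Conditions: t-BuLi (2 equiv), Et2O–pentane, −78 °C; CuBr·SMe2 (1 equiv), Me2S–Et2O, −78 → −40 °C; 8 (THF solution from step 4), −78 °C → rt; then 9, 0 °C → rt; aq. NH4Cl
Reagents that add atoms: iodomethane (compound 9, also a reactant above), CI
Why: This is the 1,2-metalate rearrangement of an α-alkoxyalkenyl cuprate with a saturated primary alkyl ligand, followed by methylation of the alkenylcopper with retention, so the first (E)-trisubstituted alkene should form stereospecifically (mechanism as detailed under step 7) without creating a stereocentre.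

Step 6
Reactants: 14 (S,E)-9-((tert-butyldimethylsilyl)oxy)-4,8-dimethylnon-3-en-1-ol
Product: 15 (S,E)-tert-butyl((9-iodo-2,6-dimethylnon-6-en-1-yl)oxy)dimethylsilane
Conditions: I2, PPh3, imidazole, CH2Cl2, 0 °C → rt
Reagents that add atoms: iodine, II
Why: Appel-type iodination of a homoallylic primary alcohol proceeds by direct SN2 displacement, so allylic transposition and loss of alkene geometry are not expected.

Step 7
Reactants: 15 (S,E)-tert-butyl((9-iodo-2,6-dimethylnon-6-en-1-yl)oxy)dimethylsilane; 8 5-lithio-2,3-dihydrofuran; 9 iodomethane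
Product: 20 (S,3E,7E)-13-((tert-butyldimethylsilyl)oxy)-4,8,12-trimethyltrideca-3,7-dien-1-ol, via alkyllithium 16 (not isolated), via alkylcopper 17 (not isolated), via mixed lithium cuprate 18 (not isolated), via alkenylcopper alkoxide 19 (not isolated)
Conditions: t-BuLi (2 equiv), Et2O–pentane, −78 °C; CuBr·SMe2 (1 equiv), Me2S–Et2O, −78 → −40 °C; 8 (THF solution from step 4), −78 °C → rt; then 9, 0 °C → rt; aq. NH4Cl
Reagents that add atoms: iodomethane (compound 9, also a reactant above), CI
Why: Iodine–lithium exchange gives the homoallylic alkyllithium 16, which is converted by CuBr·SMe2 into alkylcopper 17 and by 5-lithio-2,3-dihydrofuran 8 into the mixed cuprate 18; on warming, the alkyl ligand shifts from copper to the oxygen-bearing C5 with inversion at that sp2 carbon while the ring C5–O bond breaks, so that in alkenylcopper 19 the new chain is trans and copper is cis to the oxidoethyl arm. Iodomethane then alkylates the C–Cu bond with retention, which places the methyl group cis and the chain trans to the CH2CH2OH arm, the (E)-alkene. The closest known reaction type is the 1,2-metalate rearrangement of α-alkoxyalkenyl cuprates derived from lithiated cyclic enol ethers with electrophilic trapping of the resulting alkenylcopper. No ring is closed (the dihydrofuran ring is opened) and no stereocentre is created, the remote methyl-bearing stereocentre being a spectator. The selectivity needed is alkene geometry only, and it is secured by the ring of the dihydrofuran, which fixes oxygen and C3 cis before migration, together with the stereospecific inversion and retention events. A 1:1 mixed cuprate is used so that none of the chiral alkyl chain is spent as a non-transferred ligand, and the existing (E)-alkene and the silyl ether should be inert to the organometallics at these temperatures.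

Step 8
Reactants: 20 (S,3E,7E)-13-((tert-butyldimethylsilyl)oxy)-4,8,12-trimethyltrideca-3,7-dien-1-ol
Product: 21 (S,6E,10E)-tert-butyl((13-iodo-2,6,10-trimethyltrideca-6,10-dien-1-yl)oxy)dimethylsilane
Conditions: I2, PPh3, imidazole, CH2Cl2, 0 °C → rt
Reagents that add atoms: iodine, II
Why: The same Appel-type iodination as in steps 3 and 6 applies, with the homoallylic position again excluding allylic rearrangement.

Step 9
Reactants: 21 (S,6E,10E)-tert-butyl((13-iodo-2,6,10-trimethyltrideca-6,10-dien-1-yl)oxy)dimethylsilane; 22 3-bromofuran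
Product: 24 (S,6E,10E)-tert-butyl((13-(furan-3-yl)-2,6,10-trimethyltrideca-6,10-dien-1-yl)oxy)dimethylsilane, via alkylzinc iodide 23 (not isolated)
Conditions: activated Zn dust, LiCl, THF, 40 °C; then 22, Pd(dppf)Cl2 (5 mol %), THF, 50 °C
Reagents that add atoms: none
Why: Negishi coupling of the primary alkylzinc iodide with the heteroaryl bromide runs through oxidative addition to zerovalent palladium, transmetalation and reductive elimination, and the wide bite angle of dppf should favour reductive elimination over β-hydride elimination.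

Step 10
Reactants: 24 (S,6E,10E)-tert-butyl((13-(furan-3-yl)-2,6,10-trimethyltrideca-6,10-dien-1-yl)oxy)dimethylsilane
Product: 25 (S,6E,10E)-13-(furan-3-yl)-2,6,10-trimethyltrideca-6,10-dien-1-ol
Conditions: TBAF, THF, 0 °C → rt
Reagents that add atoms: none
Why: Fluoride-induced desilylation is driven by the strong Si–F bond and is neutral enough for the furan and both alkenes.

Step 11
Reactants: 25 (S,6E,10E)-13-(furan-3-yl)-2,6,10-trimethyltrideca-6,10-dien-1-ol
Product: 26 (S,6E,10E)-13-(furan-3-yl)-2,6,10-trimethyltrideca-6,10-dienal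
Conditions: Dess–Martin periodinane, pyridine, CH2Cl2, 0 °C → rt; used crude
Reagents that add atoms: none
Why: Dess–Martin oxidation stops at the aldehyde under nearly neutral conditions, so the α-methyl stereocentre should not epimerise and the furan and alkenes should not be oxidised.

Step 12
Reactants: 27 3-methyltetronic acid
Product: 28 4-methoxy-3-methylfuran-2(5H)-one
Conditions: Me2SO4, K2CO3, acetone, reflux
Reagents that add atoms: dimethyl sulfate, COS(=O)(=O)OC
Why: O-Alkylation of the vinylogous acid with a hard methylating agent should give the 4-methyl ether, which masks the acidic OH for the enolate chemistry that follows.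

Step 13
Reactants: 28 4-methoxy-3-methylfuran-2(5H)-one; 26 (S,6E,10E)-13-(furan-3-yl)-2,6,10-trimethyltrideca-6,10-dienal
Product: 30 5-[(2S,6E,10E)-13-(furan-3-yl)-1-hydroxy-2,6,10-trimethyltrideca-6,10-dien-1-yl]-4-methoxy-3-methylfuran-2(5H)-one (diastereomer mixture at the carbinol carbon and ring C5), via lithium furanolate 29 (not isolated)
Conditions: LiN(i-Pr)2 (LDA), THF, −78 °C; then 26, −78 °C; aq. NH4Cl
Reagents that add atoms: none
Why: Deprotonation at C5 gives the aromatic 2-furanolate, which undergoes aldol addition through C5 to the aldehyde at −78 °C faster than it can enolise it, and the two new stereocentres are left uncontrolled because step 14 removes both.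

Step 14
Reactants: 30 5-[(2S,6E,10E)-13-(furan-3-yl)-1-hydroxy-2,6,10-trimethyltrideca-6,10-dien-1-yl]-4-methoxy-3-methylfuran-2(5H)-one
Product: 32 (Z)-5-[(2S,6E,10E)-13-(furan-3-yl)-2,6,10-trimethyltrideca-6,10-dien-1-ylidene]-4-methoxy-3-methylfuran-2(5H)-one, via mesylate 31 (not isolated)
Conditions: MsCl, Et3N, CH2Cl2, 0 °C; then DBU, 0 °C → rt
Reagents that add atoms: none
Why: Mesylation followed by DBU-induced E1cB elimination through the C5 anion should give the conjugated exocyclic alkene as the favoured (Z)-isomer, with the chain on the ring-oxygen side away from the 4-methoxy group, and the C18 stereocentre should survive the short exposure to base at low temperature.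

Step 15
Reactants: 32 (Z)-5-[(2S,6E,10E)-13-(furan-3-yl)-2,6,10-trimethyltrideca-6,10-dien-1-ylidene]-4-methoxy-3-methylfuran-2(5H)-one
Product: 33 variabilin, (Z)-5-[(2S,6E,10E)-13-(furan-3-yl)-2,6,10-trimethyltrideca-6,10-dien-1-ylidene]-4-hydroxy-3-methylfuran-2(5H)-one
Conditions: n-PrSLi, HMPA, rt; then 1 M HCl to pH 3, 0 °C
Reagents that add atoms: none
Why: The soft thiolate should remove the methyl group by SN2 attack at carbon, as in thiolate cleavage of methyl esters, because the tetronate anion is a good leaving group, and acidification then frees the tetronic acid without touching C18 or any alkene.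

Compound list
1 | (R)-3-bromo-2-methylpropan-1-ol | OC[C@@H](C)CBr | starting material
2 | (R)-(3-bromo-2-methylpropoxy)(tert-butyl)dimethylsilane | CC(C)(C)[Si](C)(C)OC[C@@H](C)CBr | intermediate
3 | oxirane | C1CO1 | starting material
4 | (R)-[3-((tert-butyldimethylsilyl)oxy)-2-methylpropyl]magnesium bromide | CC(C)(C)[Si](C)(C)OC[C@@H](C)C[Mg]Br | intermediate
5 | (S)-5-((tert-butyldimethylsilyl)oxy)-4-methylpentan-1-ol | CC(C)(C)[Si](C)(C)OC[C@@H](C)CCCO | intermediate
6 | (S)-tert-butyl((5-iodo-2-methylpentyl)oxy)dimethylsilane | CC(C)(C)[Si](C)(C)OC[C@@H](C)CCCI | intermediate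
7 | 2,3-dihydrofuran | C1=COCC1 | starting material
8 | 5-lithio-2,3-dihydrofuran (THF solution used at once) | [Li]C1=CCCO1 | intermediate
9 | iodomethane | CI | starting material
10 | (S)-[5-((tert-butyldimethylsilyl)oxy)-4-methylpentyl]lithium | CC(C)(C)[Si](C)(C)OC[C@@H](C)CCC[Li] | intermediate
11 | (S)-[5-((tert-butyldimethylsilyl)oxy)-4-methylpentyl]copper (Me2S-solvated) | CC(C)(C)[Si](C)(C)OC[C@@H](C)CCC[Cu] | intermediate
12 | lithium (S)-[5-((tert-butyldimethylsilyl)oxy)-4-methylpentyl](4,5-dihydrofuran-2-yl)cuprate | [Li+].CC(C)(C)[Si](C)(C)OC[C@@H](C)CCC[Cu-]C1=CCCO1 | intermediate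
13 | lithium (S,Z)-9-((tert-butyldimethylsilyl)oxy)-4-cuprio-8-methylnon-3-en-1-olate (copper cis to the oxidoethyl arm) | [Li+].CC(C)(C)[Si](C)(C)OC[C@@H](C)CCC/C([Cu])=C/CC[O-] | intermediate
14 | (S,E)-9-((tert-butyldimethylsilyl)oxy)-4,8-dimethylnon-3-en-1-ol | CC(C)(C)[Si](C)(C)OC[C@@H](C)CCC/C(C)=C/CCO | intermediate
15 | (S,E)-tert-butyl((9-iodo-2,6-dimethylnon-6-en-1-yl)oxy)dimethylsilane | CC(C)(C)[Si](C)(C)OC[C@@H](C)CCC/C(C)=C/CCI | intermediate
16 | (S,E)-[9-((tert-butyldimethylsilyl)oxy)-4,8-dimethylnon-3-en-1-yl]lithium | CC(C)(C)[Si](C)(C)OC[C@@H](C)CCC/C(C)=C/CC[Li] | intermediate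
17 | (S,E)-[9-((tert-butyldimethylsilyl)oxy)-4,8-dimethylnon-3-en-1-yl]copper (Me2S-solvated) | CC(C)(C)[Si](C)(C)OC[C@@H](C)CCC/C(C)=C/CC[Cu] | intermediate
18 | lithium (S,E)-[9-((tert-butyldimethylsilyl)oxy)-4,8-dimethylnon-3-en-1-yl](4,5-dihydrofuran-2-yl)cuprate | [Li+].CC(C)(C)[Si](C)(C)OC[C@@H](C)CCC/C(C)=C/CC[Cu-]C1=CCCO1 | intermediate
19 | lithium (S,3Z,7E)-13-((tert-butyldimethylsilyl)oxy)-4-cuprio-8,12-dimethyltrideca-3,7-dien-1-olate (copper cis to the oxidoethyl arm) | [Li+].CC(C)(C)[Si](C)(C)OC[C@@H](C)CCC/C(C)=C/CC/C([Cu])=C/CC[O-] | intermediate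
20 | (S,3E,7E)-13-((tert-butyldimethylsilyl)oxy)-4,8,12-trimethyltrideca-3,7-dien-1-ol | CC(C)(C)[Si](C)(C)OC[C@@H](C)CCC/C(C)=C/CC/C(C)=C/CCO | intermediate
21 | (S,6E,10E)-tert-butyl((13-iodo-2,6,10-trimethyltrideca-6,10-dien-1-yl)oxy)dimethylsilane | CC(C)(C)[Si](C)(C)OC[C@@H](C)CCC/C(C)=C/CC/C(C)=C/CCI | intermediate
22 | 3-bromofuran | Brc1ccoc1 | starting material
23 | (S,3E,7E)-[13-((tert-butyldimethylsilyl)oxy)-4,8,12-trimethyltrideca-3,7-dien-1-yl]zinc iodide | CC(C)(C)[Si](C)(C)OC[C@@H](C)CCC/C(C)=C/CC/C(C)=C/CC[Zn]I | intermediate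
24 | (S,6E,10E)-tert-butyl((13-(furan-3-yl)-2,6,10-trimethyltrideca-6,10-dien-1-yl)oxy)dimethylsilane | CC(C)(C)[Si](C)(C)OC[C@@H](C)CCC/C(C)=C/CC/C(C)=C/CCc1ccoc1 | intermediate
25 | (S,6E,10E)-13-(furan-3-yl)-2,6,10-trimethyltrideca-6,10-dien-1-ol | OC[C@@H](C)CCC/C(C)=C/CC/C(C)=C/CCc1ccoc1 | intermediate
26 | (S,6E,10E)-13-(furan-3-yl)-2,6,10-trimethyltrideca-6,10-dienal | O=C[C@@H](C)CCC/C(C)=C/CC/C(C)=C/CCc1ccoc1 | intermediate
27 | 3-methyltetronic acid (4-hydroxy-3-methylfuran-2(5H)-one) | CC1=C(O)COC1=O | starting material
28 | 4-methoxy-3-methylfuran-2(5H)-one | COC1=C(C)C(=O)OC1 | intermediate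
29 | lithium 4-methoxy-3-methylfuran-2-olate | [Li+].COc1coc([O-])c1C | intermediate
30 | 5-[(2S,6E,10E)-13-(furan-3-yl)-1-hydroxy-2,6,10-trimethyltrideca-6,10-dien-1-yl]-4-methoxy-3-methylfuran-2(5H)-one (diastereomer mixture at the carbinol carbon and ring C5) | COC1=C(C)C(=O)OC1C(O)[C@@H](C)CCC/C(C)=C/CC/C(C)=C/CCc1ccoc1 | intermediate
31 | methanesulfonate of 30 | COC1=C(C)C(=O)OC1C(OS(C)(=O)=O)[C@@H](C)CCC/C(C)=C/CC/C(C)=C/CCc1ccoc1 | intermediate
32 | (Z)-5-[(2S,6E,10E)-13-(furan-3-yl)-2,6,10-trimethyltrideca-6,10-dien-1-ylidene]-4-methoxy-3-methylfuran-2(5H)-one | COC1=C(C)C(=O)O/C1=C\[C@@H](C)CCC/C(C)=C/CC/C(C)=C/CCc1ccoc1 | intermediate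
33 | variabilin, (Z)-5-[(2S,6E,10E)-13-(furan-3-yl)-2,6,10-trimethyltrideca-6,10-dien-1-ylidene]-4-hydroxy-3-methylfuran-2(5H)-one | CC1=C(O)/C(=C/[C@@H](C)CCC/C(C)=C/CC/C(C)=C/CCc2ccoc2)OC1=O | target

Total step count: 15 (13 in the main line, plus the one-step preparation of the reagent solution 8 and the one-step preparation of 28).
Longest linear sequence: 13 steps, from 1 to 33 (steps 1–3, 5–11 and 13–15).

Steps most likely to fail

Step 7 (the same concern applies to step 5). The mixed cuprate may break down or exchange ligands before the 1,2-shift, which after work-up would return the protonated chain and homocoupled material. Slow methylation may also let the alkenylcopper be protonated, leaving a disubstituted alkene. The fallback makes the same two bonds in two separate operations. It sets out from 15 and from 8, made in step 4 as before. Alkylation of 8 with 15 in THF/DMPU (−30 °C → rt) should give the 5-alkyl-2,3-dihydrofuran (S,E)-tert-butyl((9-(4,5-dihydrofuran-2-yl)-2,6-dimethylnon-6-en-1-yl)oxy)dimethylsilane F1. Its enol ether C–O bond is then replaced by methyl with retention, using MeMgBr and NiCl2(PPh3)2 (5 mol %) in refluxing toluene, a nickel-catalysed Grignard coupling that opens the ring. This returns to the route at 20 with the same E geometry.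

Step 13. The basic furanolate 29 may take the α-proton of the branched aldehyde 26 instead of adding to it, which would erode C18 and return unreacted 28, and the aldolate may revert on warming. The fallback avoids strong base. It sets out from 28 and 26. Silylation of 28 with TBSOTf and Et3N (CH2Cl2, 0 °C) should give tert-butyl((4-methoxy-3-methylfuran-2-yl)oxy)dimethylsilane F2. F2 then adds through C5 to 26 in a vinylogous Mukaiyama aldol reaction promoted by BF3·OEt2 in CH2Cl2 at −78 °C. This returns to the route at 30.

Step 9. Zinc insertion may stall, or the alkylzinc may be protonated. Oxidative addition to the electron-rich 3-bromofuran may also be slow enough for β-hydride elimination and homocoupling to compete. The fallback needs no preformed organometallic. It sets out from 21 and 22, which are joined directly by nickel-catalysed reductive cross-electrophile coupling (NiI2, 4,4′-di-tert-butyl-2,2′-bipyridine, Zn dust, DMPU, 60 °C). This returns to the route at 24 and makes no new compound.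

Further compounds
F1 | step 7 | (S,E)-tert-butyl((9-(4,5-dihydrofuran-2-yl)-2,6-dimethylnon-6-en-1-yl)oxy)dimethylsilane | CC(C)(C)[Si](C)(C)OC[C@@H](C)CCC/C(C)=C/CCC1=CCCO1
F2 | step 13 | tert-butyl((4-methoxy-3-methylfuran-2-yl)oxy)dimethylsilane | COc1coc(O[Si](C)(C)C(C)(C)C)c1C
F0 | step 9 | none | none
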